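**Plan**

1. Retrosynthesis: after desilylation the target is cut at C4–H (ketone reduction), at C3–CH2OH (formaldehyde aldol) and then at C2–C3 of the tetrahydrofuran (O1, C2 aryl, C3, C4, C5 benzyl). This leads back through an enol acetal to a 1,3-dioxolan-4-one and, by its two acetal C–O bonds, to an aryllactic acid and a dihydrobenzofuran aldehyde. The aldehyde is cut at C2–C3 of its furan ring (carbenoid C–H insertion) and at the benzyl aryl ether.
2. Enabling feature: C5 of the tetrahydrofuran, bonded to O1, to C4 and to the guaiacylmethyl group, is the α-carbon of (S)-3-aryllactic acid, and C2 is an aldehyde carbon. A dioxolanone of the two therefore already joins O1, C2, C4 and C5, and only C3 has to be inserted between C2 and C4.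
3. Forward order of ring formation: dihydrobenzofuran ring (step 5), dioxolanone (step 11), tetrahydrofuranone by oxygen-to-carbon rearrangement (step 13); C3 and C4 are then functionalised on the ketone.
4. Stereochemistry: dihydrobenzofuran C2/C3 (cis, 2R,3R) from the chiral dirhodium catalyst; tetrahydrofuran C5 (S) from 3-methoxy-L-tyrosine; C2 relayed from C5 in the rearrangement; C3 set anti to the C2 aryl group in the aldol; C4 by hydroxyl-directed hydride delivery.

Key step: step 13

Assumption: Rh2(S-PTTL)4, dirhodium tetrakis[N-phthaloyl-(S)-tert-leucinate], is taken as the catalyst enantiomer that gives the (2R,3S) ester 7; if the induction runs the other way, Rh2(R-PTTL)4 is used in its place and nothing else changes.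

Shorthand: the tetrahydrofuran is numbered as in the target (O1, C2 aryl, C3, C4, C5 benzyl). ArT = 3-methoxy-4-(triisopropylsilyloxy)phenyl. DBF = (2R,3R)-3-[(tert-butyldimethylsilyloxy)methyl]-7-methoxy-2-ArT-2,3-dihydro-1-benzofuran-5-yl.

**Route**

Step 1
Reactants: 1 vanillin
Product: 2 3-methoxy-4-(triisopropylsilyloxy)benzaldehyde
Conditions: i-Pr3SiCl, imidazole, DMF, rt
Reagents that add atoms: chlorotriisopropylsilane, CC(C)[Si](Cl)(C(C)C)C(C)C
Why: Imidazole-promoted silyl ether formation on the phenol; the bulky silyl ether should withstand the basic, reducing and dilute acidic steps that follow.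

Step 2
Reactants: 2 3-methoxy-4-(triisopropylsilyloxy)benzaldehyde
Product: 3 [3-methoxy-4-(triisopropylsilyloxy)phenyl]methanol
Conditions: NaBH4, MeOH/THF, 0 °C
Reagents that add atoms: none
Why: Borohydride reduction of an aromatic aldehyde, which leaves the aryl silyl ether untouched.

Step 3
Reactants: 3 [3-methoxy-4-(triisopropylsilyloxy)phenyl]methanol; 4 methyl 4-hydroxy-3-iodo-5-methoxybenzoate (methyl 5-iodovanillate)
Product: 5 methyl 3-iodo-5-methoxy-4-(ArT-methoxy)benzoate
Conditions: PPh3, DIAD, THF, 0 °C → rt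
Reagents that add atoms: none
Why: Mitsunobu etherification, in which the acidic para-acylated phenol is alkylated by the activated benzylic alcohol under neutral conditions that spare the silyl ether and the ester.

Step 4
Reactants: 5 methyl 3-iodo-5-methoxy-4-(ArT-methoxy)benzoate
Product: 6 methyl 3-(1-diazo-2-ethoxy-2-oxoethyl)-5-methoxy-4-(ArT-methoxy)benzoate
Conditions: ethyl diazoacetate, Pd(PPh3)4 (5 mol %), Ag2CO3 (0.5 equiv), Et3N, toluene, rt
Reagents that add atoms: ethyl diazoacetate, CCOC(=O)C=[N+]=[N-]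
Why: Palladium-catalysed cross-coupling of an aryl iodide with the C–H bond of a diazoacetate (oxidative addition to zerovalent palladium, silver-assisted palladation of the diazo ester, reductive elimination), which installs the donor/acceptor diazo group without loss of N2.

Step 5
Reactants: 6 methyl 3-(1-diazo-2-ethoxy-2-oxoethyl)-5-methoxy-4-(ArT-methoxy)benzoate
Product: 7 3-ethyl 5-methyl (2R,3S)-7-methoxy-2-ArT-2,3-dihydro-1-benzofuran-3,5-dicarboxylate (2,3-cis)
Conditions: Rh2(S-PTTL)4 (1 mol %), toluene, −78 → −60 °C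
Reagents that add atoms: none
Why: Intramolecular 1,5 C–H insertion of a dirhodium donor/acceptor carbenoid into the benzylic C–H bond next to the ether oxygen, a known enantioselective entry to cis-2-aryl-2,3-dihydrobenzofuran-3-carboxylates, in which the concerted insertion should give the cis relation of C2 and C3 kinetically and the chiral phthalimido carboxylate ligands should fix the absolute sense.

Step 6
Reactants: 7 3-ethyl 5-methyl (2R,3S)-7-methoxy-2-ArT-2,3-dihydro-1-benzofuran-3,5-dicarboxylate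
Product: 8 [(2R,3R)-7-methoxy-2-ArT-2,3-dihydro-1-benzofuran-3,5-diyl]dimethanol (2,3-cis)
Conditions: i-Bu2AlH (excess), CH2Cl2, −78 → 0 °C; aq. KNaC4H4O6
Reagents that add atoms: none
Why: Reduction of both esters to primary alcohols by a Lewis acidic, non-basic hydride, so that the epimerisable C3 centre next to the ester should not be enolised.

Step 7
Reactants: 8 [(2R,3R)-7-methoxy-2-ArT-2,3-dihydro-1-benzofuran-3,5-diyl]dimethanol
Product: 9 (2R,3R)-3-(hydroxymethyl)-7-methoxy-2-ArT-2,3-dihydro-1-benzofuran-5-carbaldehyde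
Conditions: MnO2, CH2Cl2, rt
Reagents that add atoms: none
Why: Chemoselective MnO2 oxidation of the benzylic alcohol, to which the aliphatic CH2OH group on C3 is inert.

Step 8
Reactants: 9 (2R,3R)-3-(hydroxymethyl)-7-methoxy-2-ArT-2,3-dihydro-1-benzofuran-5-carbaldehyde
Product: 10 (2R,3R)-3-[(tert-butyldimethylsilyloxy)methyl]-7-methoxy-2-ArT-2,3-dihydro-1-benzofuran-5-carbaldehyde (DBF–CHO)
Conditions: t-BuMe2SiCl, imidazole, DMF, rt
Reagents that add atoms: tert-butylchlorodimethylsilane, CC(C)(C)[Si](C)(C)Cl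
Why: Standard silylation of the remaining primary alcohol, needed because a free hydroxyl would consume the titanium, aluminium and amide reagents used later.

Step 9
Reactants: 11 3-methoxy-L-tyrosine
Product: 12 (S)-2-amino-3-ArT-propanoic acid (O-triisopropylsilyl-3-methoxy-L-tyrosine)
Conditions: i-Pr3SiCl, DBU, MeCN, 0 °C → rt
Reagents that add atoms: chlorotriisopropylsilane, CC(C)[Si](Cl)(C(C)C)C(C)C
Why: Selective O-silylation of a tyrosine-type amino acid, in which the phenoxide formed with the amidine base is silylated while the amino acid stays zwitterionic; protecting the phenol first blocks ring nitrosation in the next step.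

Step 10
Reactants: 12 (S)-2-amino-3-ArT-propanoic acid
Product: 13 (S)-2-hydroxy-3-ArT-propanoic acid
Conditions: NaNO2, 1 M H2SO4, H2O/1,4-dioxane, 0 °C → rt
Reagents that add atoms: water, O
Why: Diazotisation of the α-amino acid, in which the carboxylate displaces N2 to an α-lactone that water opens, two inversions and hence net retention, so the S centre that becomes C5 is kept.

Step 11
Reactants: 13 (S)-2-hydroxy-3-ArT-propanoic acid; 10 DBF–CHO
Product: 15 (2S,5S)-2-DBF-5-(ArT-methyl)-1,3-dioxolan-4-one (2,5-cis), via bis(trimethylsilyl) derivative 14 (not isolated)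
Conditions: (Me3Si)2NH, THF, rt, then evaporation; 10, Me3SiOTf (20 mol %), CH2Cl2, −78 °C; pyridine
Reagents that add atoms: none
Why: Silyl triflate-catalysed condensation of a bis-silylated α-hydroxy acid with an aldehyde (Noyori-type acetalisation) closes the dioxolanone at low temperature with loss of hexamethyldisiloxane, and the existing C5 centre should direct the new acetal centre cis, although that centre is erased again in step 13.

Step 12
Reactants: 15 (2S,5S)-2-DBF-5-(ArT-methyl)-1,3-dioxolan-4-one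
Product: 16 (2S,5S)-2-DBF-5-(ArT-methyl)-4-methylidene-1,3-dioxolane (2,5-cis)
Conditions: Cp2TiMe2, toluene/THF, 65 °C, dark
Reagents that add atoms: dimethyltitanocene, C[Ti](C)(C1C=CC=C1)C1C=CC=C1
Why: Petasis methylenation, in which the titanium methylidene released on heating converts the lactone-type carbonyl into the exocyclic enol ether through an oxatitanacyclobutane under conditions that are neither acidic nor basic, so the acetal and the C5 centre should be preserved.

Step 13
Reactants: 16 (2S,5S)-2-DBF-5-(ArT-methyl)-4-methylidene-1,3-dioxolane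
Product: 17 (2S,5S)-2-DBF-5-(ArT-methyl)tetrahydrofuran-4-one (target numbering, 2,5-cis)
Conditions: Me2AlCl (2 equiv), CH2Cl2, −78 °C; aq. NaHCO3 at −78 °C
Reagents that add atoms: none
Why: Me2AlCl binds the enol ether oxygen O3 of the dioxolane and the acetal bond C2–O3 ionises, giving an oxocarbenium ion at C2 that the electron-rich dihydrobenzofuran ring stabilises and an aluminium enolate (O–C4=CH2) that stays tied to it through O1 and C5; the enolate carbon then adds to C2, so that the new C2–C3 bond closes the tetrahydrofuran-4-one in an oxygen-to-carbon 1,3-shift of the Petasis–Ferrier type. The closest known reaction is the aluminium-promoted rearrangement of 4-methylene-1,3-dioxolanes made from dioxolanones to 2,5-cis tetrahydrofuran-3-ones, and of the homologous dioxanes to tetrahydropyranones. The one ring closes in a 5-(enolendo)-endo-trig mode, formally disfavoured but open here because a free oxocarbenium ion and a flexible metal enolate react within one tethered ion pair. The one new stereocentre, C2, is controlled by C5: in the envelope transition state the aryl group on the E-oxocarbenium ion and the benzyl group on C5 both lie pseudoequatorial, which places them cis, and the same isomer is the more stable ketone. The step needs cleavage of C2–O3 in preference to C2–O1, secured because only the enol ether oxygen leaves as an enolate while the other ionisation is unproductive and reversible, and it needs C5 to stay intact, secured because the C5–O1 bond is never broken and the ketone is freed only on cold quench. The acetal configuration of 16 is lost in the ion pair, so any trans-dioxolane should converge on the same product.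

Step 14
Reactants: 17 (2S,5S)-2-DBF-5-(ArT-methyl)tetrahydrofuran-4-one
Product: 19 (2S,5S)-2-DBF-5-(ArT-methyl)-4-(trimethylsilyloxy)-2,5-dihydrofuran (target numbering), via lithium enolate 18 (not isolated)
Conditions: LiN(i-Pr)2, THF, −78 °C; then Me3SiCl, Et3N, −78 → 0 °C
Reagents that add atoms: chlorotrimethylsilane, C[Si](C)(C)Cl
Why: Kinetic enolate formation with a hindered amide base should remove a proton from the unhindered C3 methylene and not from the tertiary, oxygen-bearing C5, and O-silylation fixes that regiochemistry, while at −78 °C the endocyclic enolate should not expel O1 because the C2–O1 bond lies close to the enolate plane.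

Step 15
Reactants: 19 (2S,5S)-2-DBF-5-(ArT-methyl)-4-(trimethylsilyloxy)-2,5-dihydrofuran
Product: 20 (2S,3R,5S)-2-DBF-3-(hydroxymethyl)-5-(ArT-methyl)tetrahydrofuran-4-one (target numbering, 2,3-trans, 2,5-cis)
Conditions: aq. HCHO (37 %), Yb(OTf)3 (10 mol %), THF, rt
Reagents that add atoms: formaldehyde, C=O
Why: Lanthanide triflate-catalysed Mukaiyama aldol reaction with aqueous formaldehyde, in which the electrophile should add to C3 from the face opposite the neighbouring C2 aryl group to give the 2,3-trans ketone, which is also the more stable epimer.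

Step 16
Reactants: 20 (2S,3R,5S)-2-DBF-3-(hydroxymethyl)-5-(ArT-methyl)tetrahydrofuran-4-one
Product: 21 (2S,3S,4S,5S)-2-DBF-3-(hydroxymethyl)-5-(ArT-methyl)tetrahydrofuran-4-ol (target numbering)
Conditions: Me4NBH(OAc)3, MeCN/AcOH (1:1), −30 °C
Reagents that add atoms: none
Why: Evans–Saksena hydroxyl-directed reduction, in which the primary hydroxyl replaces an acetate on boron and the hydride is delivered through a six-membered transition state to the ketone face that carries the CH2OH group, so the C4 hydroxyl should end trans to C3–CH2OH and cis to the C5 benzyl group, which is also the less hindered direction of attack.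

Step 17
Reactants: 21 (2S,3S,4S,5S)-2-DBF-3-(hydroxymethyl)-5-(ArT-methyl)tetrahydrofuran-4-ol
Product: 22 CNP0179668.1, (2S,3S,4S,5S)-2-[(2R,3R)-2-(4-hydroxy-3-methoxyphenyl)-3-(hydroxymethyl)-7-methoxy-2,3-dihydro-1-benzofuran-5-yl]-3-(hydroxymethyl)-5-[(4-hydroxy-3-methoxyphenyl)methyl]tetrahydrofuran-4-ol (target numbering)
Conditions: Bu4NF, AcOH, THF, 0 °C → rt
Reagents that add atoms: none
Why: Fluoride-mediated cleavage of the two aryl triisopropylsilyl ethers and the alkyl tert-butyldimethylsilyl ether, with acetic acid buffering the phenoxides so that the para-hydroxybenzyl ethers at C2 of both oxygen rings should not open through quinone methides.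

**Compound list**

1 | vanillin | COc1cc(C=O)ccc1O | starting material
2 | 3-methoxy-4-(triisopropylsilyloxy)benzaldehyde | COc1cc(C=O)ccc1O[Si](C(C)C)(C(C)C)C(C)C | intermediate
3 | [3-methoxy-4-(triisopropylsilyloxy)phenyl]methanol | COc1cc(CO)ccc1O[Si](C(C)C)(C(C)C)C(C)C | intermediate
4 | methyl 4-hydroxy-3-iodo-5-methoxybenzoate | COC(=O)c1cc(I)c(O)c(OC)c1 | starting material
5 | methyl 3-iodo-5-methoxy-4-{[3-methoxy-4-(triisopropylsilyloxy)phenyl]methoxy}benzoate | COC(=O)c1cc(I)c(OCc2ccc(O[Si](C(C)C)(C(C)C)C(C)C)c(OC)c2)c(OC)c1 | intermediate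
6 | methyl 3-(1-diazo-2-ethoxy-2-oxoethyl)-5-methoxy-4-{[3-methoxy-4-(triisopropylsilyloxy)phenyl]methoxy}benzoate | CCOC(=O)C(=[N+]=[N-])c1cc(C(=O)OC)cc(OC)c1OCc1ccc(O[Si](C(C)C)(C(C)C)C(C)C)c(OC)c1 | intermediate
7 | 3-ethyl 5-methyl (2R,3S)-7-methoxy-2-[3-methoxy-4-(triisopropylsilyloxy)phenyl]-2,3-dihydro-1-benzofuran-3,5-dicarboxylate (2,3-cis) | COC(=O)c1cc(OC)c2c(c1)[C@H](C(=O)OCC)[C@H](c1ccc(O[Si](C(C)C)(C(C)C)C(C)C)c(OC)c1)O2 | intermediate
8 | {(2R,3R)-7-methoxy-2-[3-methoxy-4-(triisopropylsilyloxy)phenyl]-2,3-dihydro-1-benzofuran-3,5-diyl}dimethanol (2,3-cis) | OCc1cc(OC)c2c(c1)[C@H](CO)[C@H](c1ccc(O[Si](C(C)C)(C(C)C)C(C)C)c(OC)c1)O2 | intermediate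
9 | (2R,3R)-3-(hydroxymethyl)-7-methoxy-2-[3-methoxy-4-(triisopropylsilyloxy)phenyl]-2,3-dihydro-1-benzofuran-5-carbaldehyde | O=Cc1cc(OC)c2c(c1)[C@H](CO)[C@H](c1ccc(O[Si](C(C)C)(C(C)C)C(C)C)c(OC)c1)O2 | intermediate
10 | (2R,3R)-3-[(tert-butyldimethylsilyloxy)methyl]-7-methoxy-2-[3-methoxy-4-(triisopropylsilyloxy)phenyl]-2,3-dihydro-1-benzofuran-5-carbaldehyde | O=Cc1cc(OC)c2c(c1)[C@H](CO[Si](C)(C)C(C)(C)C)[C@H](c1ccc(O[Si](C(C)C)(C(C)C)C(C)C)c(OC)c1)O2 | intermediate
11 | 3-methoxy-L-tyrosine | COc1cc(C[C@H](N)C(=O)O)ccc1O | starting material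
12 | (S)-2-amino-3-[3-methoxy-4-(triisopropylsilyloxy)phenyl]propanoic acid | COc1cc(C[C@H](N)C(=O)O)ccc1O[Si](C(C)C)(C(C)C)C(C)C | intermediate
13 | (S)-2-hydroxy-3-[3-methoxy-4-(triisopropylsilyloxy)phenyl]propanoic acid | COc1cc(C[C@H](O)C(=O)O)ccc1O[Si](C(C)C)(C(C)C)C(C)C | intermediate
14 | trimethylsilyl (S)-3-[3-methoxy-4-(triisopropylsilyloxy)phenyl]-2-(trimethylsilyloxy)propanoate (formed in the flask in step 11) | COc1cc(C[C@H](O[Si](C)(C)C)C(=O)O[Si](C)(C)C)ccc1O[Si](C(C)C)(C(C)C)C(C)C | intermediate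
15 | (2S,5S)-2-{(2R,3R)-3-[(tert-butyldimethylsilyloxy)methyl]-7-methoxy-2-[3-methoxy-4-(triisopropylsilyloxy)phenyl]-2,3-dihydro-1-benzofuran-5-yl}-5-{[3-methoxy-4-(triisopropylsilyloxy)phenyl]methyl}-1,3-dioxolan-4-one (2,5-cis) | O=C1O[C@@H](c2cc(OC)c3c(c2)[C@H](CO[Si](C)(C)C(C)(C)C)[C@H](c2ccc(O[Si](C(C)C)(C(C)C)C(C)C)c(OC)c2)O3)O[C@H]1Cc1ccc(O[Si](C(C)C)(C(C)C)C(C)C)c(OC)c1 | intermediate
16 | (2S,5S)-2-{(2R,3R)-3-[(tert-butyldimethylsilyloxy)methyl]-7-methoxy-2-[3-methoxy-4-(triisopropylsilyloxy)phenyl]-2,3-dihydro-1-benzofuran-5-yl}-5-{[3-methoxy-4-(triisopropylsilyloxy)phenyl]methyl}-4-methylidene-1,3-dioxolane (2,5-cis) | C=C1O[C@@H](c2cc(OC)c3c(c2)[C@H](CO[Si](C)(C)C(C)(C)C)[C@H](c2ccc(O[Si](C(C)C)(C(C)C)C(C)C)c(OC)c2)O3)O[C@H]1Cc1ccc(O[Si](C(C)C)(C(C)C)C(C)C)c(OC)c1 | intermediate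
17 | (2S,5S)-2-{(2R,3R)-3-[(tert-butyldimethylsilyloxy)methyl]-7-methoxy-2-[3-methoxy-4-(triisopropylsilyloxy)phenyl]-2,3-dihydro-1-benzofuran-5-yl}-5-{[3-methoxy-4-(triisopropylsilyloxy)phenyl]methyl}tetrahydrofuran-4-one (target numbering, 2,5-cis) | COc1cc(C[C@@H]2O[C@H](c3cc(OC)c4c(c3)[C@H](CO[Si](C)(C)C(C)(C)C)[C@H](c3ccc(O[Si](C(C)C)(C(C)C)C(C)C)c(OC)c3)O4)CC2=O)ccc1O[Si](C(C)C)(C(C)C)C(C)C | intermediate
18 | lithium C3=C4 enolate of ketone 17 (formed in the flask in step 14) | [Li+].COc1cc(C[C@@H]2O[C@H](c3cc(OC)c4c(c3)[C@H](CO[Si](C)(C)C(C)(C)C)[C@H](c3ccc(O[Si](C(C)C)(C(C)C)C(C)C)c(OC)c3)O4)C=C2[O-])ccc1O[Si](C(C)C)(C(C)C)C(C)C | intermediate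
19 | (2S,5S)-2-{(2R,3R)-3-[(tert-butyldimethylsilyloxy)methyl]-7-methoxy-2-[3-methoxy-4-(triisopropylsilyloxy)phenyl]-2,3-dihydro-1-benzofuran-5-yl}-5-{[3-methoxy-4-(triisopropylsilyloxy)phenyl]methyl}-4-(trimethylsilyloxy)-2,5-dihydrofuran (target numbering) | COc1cc(C[C@@H]2O[C@H](c3cc(OC)c4c(c3)[C@H](CO[Si](C)(C)C(C)(C)C)[C@H](c3ccc(O[Si](C(C)C)(C(C)C)C(C)C)c(OC)c3)O4)C=C2O[Si](C)(C)C)ccc1O[Si](C(C)C)(C(C)C)C(C)C | intermediate
20 | (2S,3R,5S)-2-{(2R,3R)-3-[(tert-butyldimethylsilyloxy)methyl]-7-methoxy-2-[3-methoxy-4-(triisopropylsilyloxy)phenyl]-2,3-dihydro-1-benzofuran-5-yl}-3-(hydroxymethyl)-5-{[3-methoxy-4-(triisopropylsilyloxy)phenyl]methyl}tetrahydrofuran-4-one (target numbering) | COc1cc(C[C@@H]2O[C@H](c3cc(OC)c4c(c3)[C@H](CO[Si](C)(C)C(C)(C)C)[C@H](c3ccc(O[Si](C(C)C)(C(C)C)C(C)C)c(OC)c3)O4)[C@@H](CO)C2=O)ccc1O[Si](C(C)C)(C(C)C)C(C)C | intermediate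
21 | (2S,3S,4S,5S)-2-{(2R,3R)-3-[(tert-butyldimethylsilyloxy)methyl]-7-methoxy-2-[3-methoxy-4-(triisopropylsilyloxy)phenyl]-2,3-dihydro-1-benzofuran-5-yl}-3-(hydroxymethyl)-5-{[3-methoxy-4-(triisopropylsilyloxy)phenyl]methyl}tetrahydrofuran-4-ol (target numbering) | COc1cc(C[C@@H]2O[C@H](c3cc(OC)c4c(c3)[C@H](CO[Si](C)(C)C(C)(C)C)[C@H](c3ccc(O[Si](C(C)C)(C(C)C)C(C)C)c(OC)c3)O4)[C@@H](CO)[C@@H]2O)ccc1O[Si](C(C)C)(C(C)C)C(C)C | intermediate
22 | CNP0179668.1, (2S,3S,4S,5S)-2-[(2R,3R)-2-(4-hydroxy-3-methoxyphenyl)-3-(hydroxymethyl)-7-methoxy-2,3-dihydro-1-benzofuran-5-yl]-3-(hydroxymethyl)-5-[(4-hydroxy-3-methoxyphenyl)methyl]tetrahydrofuran-4-ol (target numbering) | COc1cc(C[C@@H]2O[C@H](c3cc(OC)c4c(c3)[C@H](CO)[C@H](c3ccc(O)c(OC)c3)O4)[C@@H](CO)[C@@H]2O)ccc1O | target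

**Step count and risks**

Total step count: 17. Longest linear sequence: 15 steps (steps 1–8 and 11–17, from vanillin); the two-step branch 9–10 from 3-methoxy-L-tyrosine joins at step 11.

Steps most likely to fail:

1. Step 13. The tethered ion pair may lose the aldehyde instead of forming the C–C bond. The Lewis acid may also ionise the benzylic C2–O bond of the cis-dihydrobenzofuran and let that ring relax to the trans form. The freshly formed ketone may epimerise at C5 while still bound to aluminium. Fallback: starting from 16, the rearrangement is run under reducing conditions with i-Bu3Al (CH2Cl2, −78 → 0 °C), the variant established for this dioxolane series. The ketone is then reduced as it forms by β-hydride transfer from an isobutyl group and is never exposed to the Lewis acid. This should give the 2,5-cis tetrahydrofuran-4-ol F1, whose hydroxyl is expected cis to the C5 substituent, although its configuration is immaterial. Oxidation with Dess–Martin periodinane and NaHCO3 in CH2Cl2 returns to 17.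

2. Step 5. Enantiofacial discrimination by the catalyst may be insufficient on this trisubstituted, ester-bearing arene, or some trans isomer may leak through. Fallback, which replaces catalyst control by classical resolution: it starts from hydroxy aldehyde 9 of inadequate enantiomeric purity (in the limit, racemic cis material from the same sequence run with Rh2(OAc)4). Acylation with (1S)-camphanic chloride (Et3N, DMAP, CH2Cl2) gives the (1S,4R)-camphanate of 9 F2 and the (1S,4R)-camphanate of ent-9 F3. The two are separated by crystallisation or chromatography, and methanolysis of the former (K2CO3, MeOH, 0 °C) comes back to 9 as a single enantiomer. Any ent-10 that survives would become a diastereomer of 15 after union with enantiopure 13 and could also be removed there.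

3. Step 14. Deprotonation at C5 may compete with that at C3, or the lithium enolate may open the ring by β-elimination of O1. Fallback: starting from 17, soft enolisation with (c-C6H11)2BCl and Et3N in Et2O (−78 → 0 °C), known to occur away from an α-oxygenated methine, should give the dicyclohexylboron enolate of 17 F4. Gaseous formaldehyde from cracked paraformaldehyde at −78 °C, followed by buffered work-up, then leads directly to 20, so that steps 14 and 15 are both replaced.

Further compounds
F1 | step 13 | (2S,4S,5S)-2-{(2R,3R)-3-[(tert-butyldimethylsilyloxy)methyl]-7-methoxy-2-[3-methoxy-4-(triisopropylsilyloxy)phenyl]-2,3-dihydro-1-benzofuran-5-yl}-5-{[3-methoxy-4-(triisopropylsilyloxy)phenyl]methyl}tetrahydrofuran-4-ol (target numbering) | COc1cc(C[C@@H]2O[C@H](c3cc(OC)c4c(c3)[C@H](CO[Si](C)(C)C(C)(C)C)[C@H](c3ccc(O[Si](C(C)C)(C(C)C)C(C)C)c(OC)c3)O4)C[C@@H]2O)ccc1O[Si](C(C)C)(C(C)C)C(C)C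
F2 | step 5 | {(2R,3R)-5-formyl-7-methoxy-2-[3-methoxy-4-(triisopropylsilyloxy)phenyl]-2,3-dihydro-1-benzofuran-3-yl}methyl (1S,4R)-4,7,7-trimethyl-3-oxo-2-oxabicyclo[2.2.1]heptane-1-carboxylate | O=Cc1cc(OC)c2c(c1)[C@H](COC(=O)[C@@]34CC[C@@](C)(C(=O)O3)C4(C)C)[C@H](c1ccc(O[Si](C(C)C)(C(C)C)C(C)C)c(OC)c1)O2
F3 | step 5 | {(2S,3S)-5-formyl-7-methoxy-2-[3-methoxy-4-(triisopropylsilyloxy)phenyl]-2,3-dihydro-1-benzofuran-3-yl}methyl (1S,4R)-4,7,7-trimethyl-3-oxo-2-oxabicyclo[2.2.1]heptane-1-carboxylate | O=Cc1cc(OC)c2c(c1)[C@@H](COC(=O)[C@@]34CC[C@@](C)(C(=O)O3)C4(C)C)[C@@H](c1ccc(O[Si](C(C)C)(C(C)C)C(C)C)c(OC)c1)O2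
F4 | step 14 | dicyclohexylboron C3=C4 enolate of ketone 17 | COc1cc(C[C@@H]2O[C@H](c3cc(OC)c4c(c3)[C@H](CO[Si](C)(C)C(C)(C)C)[C@H](c3ccc(O[Si](C(C)C)(C(C)C)C(C)C)c(OC)c3)O4)C=C2OB(C2CCCCC2)C2CCCCC2)ccc1O[Si](C(C)C)(C(C)C)C(C)C
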